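**Retrosynthetic overview**
- The target, oxacyclopentatriacontan-2-one (C34H66O2), is a single unsubstituted 35-membered ring made of O1, the carbonyl carbon C2 and thirty-three CH2 groups (C3–C35). It has no stereocentre.
- The strategy rests on one feature. Deleting ring atom O1 leaves the 34-carbon ring of cyclotetratriacontanone, whose two α-CH2 groups are equivalent. The O1–C35 bond is therefore made last by Baeyer–Villiger insertion, which can give only one lactone.
- The carbocycle is cut between its carbonyl carbon and one α-carbon (C1–C2 of the acyloin). This leads back to the two identical ester carbonyls of linear dimethyl tetratriacontanedioate, joined by acyloin closure with silyl trapping.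
- The C34 diester is cut at its central C17–C18 bond into two molecules of monomethyl octadecanedioate (Kolbe dimerisation), made from the C18 diacid.
- Ring order: the 34-membered carbocycle is closed in step 4 and enlarged by one oxygen atom to the 35-membered lactone in step 7.

Key step: step 4

Assumption: the enediol ether of step 4 is drawn as its Z isomer; any E isomer formed beside it would give the same acyloin in step 5 and would simply be carried along.

**Step 1**
Reactants: 1 octadecanedioic acid; 2 methanol
Product: 3 dimethyl octadecanedioate
Conditions: cat. H2SO4, MeOH, reflux
Reagents that add atoms: methanol, CO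
Why: Fischer esterification, an acid-catalysed acyl substitution driven to the diester by the large excess of methanol, and the product should crystallise on cooling.

**Step 2**
Reactants: 3 dimethyl octadecanedioate
Product: 5 18-methoxy-18-oxooctadecanoic acid (monomethyl octadecanedioate), via barium half-ester salt 4 (not isolated)
Conditions: Ba(OH)2 (0.5 equiv), dry MeOH, 45 °C; then aq. HCl, EtOAc
Reagents that add atoms: barium hydroxide Ba(OH)2, [Ba+2].[OH-].[OH-]
Why: Half-saponification (BAc2 ester hydrolysis) with half a molar equivalent of Ba(OH)2, in which salt 4 should precipitate from methanol as it forms and so shield the second ester from hydroxide, while unreacted 3 can be recovered and recycled.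

**Step 3**
Reactants: 5 18-methoxy-18-oxooctadecanoic acid (two molecules)
Product: 6 dimethyl tetratriacontanedioate
Conditions: NaOMe (0.05 equiv), MeOH–pyridine, Pt anode/Pt cathode, undivided cell, constant current at high current density, 50–55 °C
Reagents that add atoms: none
Why: Kolbe anodic decarboxylative dimerisation, in which one-electron oxidation of the carboxylate at platinum and loss of CO2 should give a high surface concentration of primary ω-methoxycarbonylalkyl radicals that pair to form the central C17–C18 bond, the remote methyl ester being inert.

**Step 4**
Reactants: 6 dimethyl tetratriacontanedioate; 7 chlorotrimethylsilane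
Product: 10 (Z)-1,2-bis(trimethylsilyloxy)cyclotetratriacont-1-ene, via cyclotetratriacontane-1,2-dione 8 (not isolated), via disodium enediolate 9 (not isolated)
Conditions: Na (5 equiv, molten, finely dispersed), Me3SiCl (6 equiv, freshly distilled), toluene, reflux, hot dilute toluene solution of 6 and Me3SiCl added over ca. 24 h, high-speed stirring, Ar
Reagents that add atoms: chlorotrimethylsilane, C[Si](C)(C)Cl
Why: Acyloin condensation in its silyl-trapping (Rühlmann) form: molten dispersed sodium passes one electron to each ester carbonyl, the two ketyl radical anions join carbon to carbon to make C1–C2, loss of two methoxides gives dione 8, two more electrons give enediolate 9, and 7 caps both oxygens to give 10. This is the classical reaction type for carbocycles from α,ω-diesters and is known to hold up for rings far beyond twenty members, where polar cyclisations fall off. The one ring formed, the 34-membered carbocycle, closes end to end by radical-anion pairing in which both C=O bonds stay outside the new ring (exo at each terminus), and since both polar chain ends should sit on the sodium surface the closure is expected to be little penalised by the thirty-two intervening CH2 groups. No stereocentre is created; the sodium-bridged enediolate should deliver the Z enediol ether, and this geometry is erased in step 5. The step needs intramolecular pairing to win over chain growth and needs Claisen- or Dieckmann-type condensation to stay silent: slow addition of a hot dilute solution keeps free 6 scarce, the two ends are identical so only one mode of pairing exists, and 7 removes each methoxide as MeOSiMe3 as it is released. Toluene is preferred to a higher-boiling arene because its reflux lies just above the melting point of sodium while volatile 7 can still be held in the pot by an efficient condenser.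

**Step 5**
Reactants: 10 (Z)-1,2-bis(trimethylsilyloxy)cyclotetratriacont-1-ene; 2 methanol
Product: 11 (±)-2-hydroxycyclotetratriacontanone
Conditions: cat. HCl, degassed MeOH–THF, 40 °C, N2
Reagents that add atoms: none
Why: Acid-catalysed methanolysis of both O–Si bonds of the silyl enol ether and tautomerisation should give the racemic α-hydroxy ketone, whose single stereocentre needs no control because step 6 removes it, and oxygen is excluded to avoid oxidation back to dione 8.

**Step 6**
Reactants: 11 (±)-2-hydroxycyclotetratriacontanone
Product: 12 cyclotetratriacontanone
Conditions: Zn dust, conc. aq. HCl, AcOH–toluene, 75–80 °C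
Reagents that add atoms: none
Why: Dissolving-metal deoxygenation of an α-hydroxy ketone, in which electron transfer from zinc to the carbonyl expels the protonated α-hydroxyl as water and the resulting zinc enolate is protonated, and because C1 and C2 are equivalent in the ring only one ketone can result.

**Step 7**
Reactants: 12 cyclotetratriacontanone
Product: 14 oxacyclopentatriacontan-2-one (34-tetratriacontanolide), via Criegee adduct 13 (not isolated)
Conditions: (CF3CO)2O, urea·H2O2, Na2HPO4, CH2Cl2, 0 °C to reflux
Reagents that add atoms: urea–hydrogen peroxide, OO.NC(N)=O (source of the inserted oxygen); it acts as trifluoroperacetic acid, OOC(=O)C(F)(F)F, made in the flask with trifluoroacetic anhydride, O=C(OC(=O)C(F)(F)F)C(F)(F)F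
Why: Baeyer–Villiger oxidation, in which trifluoroperacetic acid adds to the ketone to give adduct 13 and an α-CH2 migrates from carbon to oxygen with loss of trifluoroacetate; the two α-carbons are equivalent, so only the 35-membered lactone can form, and the phosphate buffer should prevent acid-induced opening of the product.

**Compound list**
1 | octadecanedioic acid | OC(=O)CCCCCCCCCCCCCCCCC(=O)O | starting material
2 | methanol | CO | starting material
3 | dimethyl octadecanedioate | COC(=O)CCCCCCCCCCCCCCCCC(=O)OC | intermediate
4 | barium bis(18-methoxy-18-oxooctadecanoate) | [Ba+2].[O-]C(=O)CCCCCCCCCCCCCCCCC(=O)OC.[O-]C(=O)CCCCCCCCCCCCCCCCC(=O)OC | intermediate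
5 | 18-methoxy-18-oxooctadecanoic acid | COC(=O)CCCCCCCCCCCCCCCCC(=O)O | intermediate
6 | dimethyl tetratriacontanedioate | COC(=O)CCCCCCCCCCCCCCCCCCCCCCCCCCCCCCCCC(=O)OC | intermediate
7 | chlorotrimethylsilane | C[Si](C)(C)Cl | starting material
8 | cyclotetratriacontane-1,2-dione | O=C1C(=O)CCCCCCCCCCCCCCCCCCCCCCCCCCCCCCCC1 | intermediate
9 | disodium (Z)-cyclotetratriacont-1-ene-1,2-diolate | [Na+].[Na+].[O-]/C1=C(\[O-])CCCCCCCCCCCCCCCCCCCCCCCCCCCCCCCC1 | intermediate
10 | (Z)-1,2-bis(trimethylsilyloxy)cyclotetratriacont-1-ene | C[Si](C)(C)O/C1=C(\O[Si](C)(C)C)CCCCCCCCCCCCCCCCCCCCCCCCCCCCCCCC1 | intermediate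
11 | (±)-2-hydroxycyclotetratriacontanone (racemic) | O=C1C(O)CCCCCCCCCCCCCCCCCCCCCCCCCCCCCCCC1 | intermediate
12 | cyclotetratriacontanone | O=C1CCCCCCCCCCCCCCCCCCCCCCCCCCCCCCCCC1 | intermediate
13 | 1-hydroxycyclotetratriacontyl trifluoroperacetate (Criegee adduct) | OC1(OOC(=O)C(F)(F)F)CCCCCCCCCCCCCCCCCCCCCCCCCCCCCCCCC1 | intermediate
14 | oxacyclopentatriacontan-2-one | O=C1CCCCCCCCCCCCCCCCCCCCCCCCCCCCCCCCCO1 | target

**Total step count:** 7. **Longest linear sequence:** 7 steps (1 to 14).

**Steps most likely to fail**

Step 4 (acyloin closure).
- Risk: intermolecular ketyl coupling and chain growth may outrun ring closure. The sparingly soluble diester may also foul the sodium surface, so that conversion stalls.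
- Fallback: it sets out from 6 and comes back at 14. It gives up the carbocycle and forms the O1–C2 ester bond instead.
- One ester of 6 would be saponified with one equivalent of KOH in hot THF–MeOH, followed by acid work-up, to 34-methoxy-34-oxotetratriacontanoic acid F1.
- The free acid would be reduced chemoselectively with BH3·SMe2 in warm THF to methyl 34-hydroxytetratriacontanoate F2.
- The remaining ester would be hydrolysed with KOH in aqueous THF–EtOH to 34-hydroxytetratriacontanoic acid F3.
- Yamaguchi macrolactonisation would follow. Treatment with 2,4,6-trichlorobenzoyl chloride and Et3N in THF gives 34-hydroxytetratriacontanoic 2,4,6-trichlorobenzoic anhydride F4. Slow addition of F4 to DMAP in refluxing toluene should then close the 35-membered ring to 14.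

Step 3 (Kolbe dimerisation).
- Risk: the poorly soluble product may passivate the anode. Further oxidation of the radical to the cation (Hofer–Moest pathway) may also divert material to ethers and alkenes instead of the dimer.
- Fallback: it sets out from 5 and comes back at 6.
- Treatment of 5 with KOH and AgNO3 would give silver 18-methoxy-18-oxooctadecanoate F5.
- After rigorous drying, F5 would undergo Hunsdiecker bromodecarboxylation (Br2, dry CCl4, reflux) to methyl 17-bromoheptadecanoate F6.
- Nickel-catalysed reductive homocoupling of this primary bromide would then make the same central C–C bond without electrochemistry and give 6. The conditions would be cat. NaI, cat. NiCl2(dme), a terpyridine ligand, Mn powder, DMF, 50 °C.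

Step 6 (zinc/HCl deoxygenation).
- Risk: Clemmensen-type over-reduction of the new ketone towards the hydrocarbon is possible. Conversion may also be incomplete because the waxy substrate dissolves poorly in the acidic medium.
- Fallback: it sets out from 11 and comes back at 12.
- Acetylation (Ac2O, pyridine, cat. DMAP, warm CH2Cl2) would give 2-oxocyclotetratriacontyl acetate F7.
- F7 would be cleaved with SmI2 in THF–MeOH at 0 °C to room temperature. This is a homogeneous, neutral single-electron reduction that expels acetate by way of the samarium enolate. It should leave an isolated dialkyl ketone untouched, giving 12.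

**Further compounds**
F1 | step 4 | 34-methoxy-34-oxotetratriacontanoic acid | COC(=O)CCCCCCCCCCCCCCCCCCCCCCCCCCCCCCCCC(=O)O
F2 | step 4 | methyl 34-hydroxytetratriacontanoate | COC(=O)CCCCCCCCCCCCCCCCCCCCCCCCCCCCCCCCCO
F3 | step 4 | 34-hydroxytetratriacontanoic acid | OC(=O)CCCCCCCCCCCCCCCCCCCCCCCCCCCCCCCCCO
F4 | step 4 | 34-hydroxytetratriacontanoic 2,4,6-trichlorobenzoic anhydride | Clc1cc(Cl)c(C(=O)OC(=O)CCCCCCCCCCCCCCCCCCCCCCCCCCCCCCCCCO)c(Cl)c1
F5 | step 3 | silver 18-methoxy-18-oxooctadecanoate | [Ag+].[O-]C(=O)CCCCCCCCCCCCCCCCC(=O)OC
F6 | step 3 | methyl 17-bromoheptadecanoate | COC(=O)CCCCCCCCCCCCCCCCBr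
F7 | step 6 | 2-oxocyclotetratriacontyl acetate (racemic) | CC(=O)OC1C(=O)CCCCCCCCCCCCCCCCCCCCCCCCCCCCCCCC1
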